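Start from the amounts: in the asked flask c(E) is 0.13 M against 0.195 M for c(Q), so there E is the reagent charged in the smaller amount, the limiting reagent, and its balance is the one to write. Whatever of the charge is neither E nor J is the gap, and in the south-east run it stands at 10.3% at 5.00 min.

in all of them: Q 0.195 M

| flask | E | remark | time |
|---|---|---|---|
| south-east | 0.13 M | the very flask that is asked about, followed so far |  |
| north-east | 0.20 M | run made earlier |  |
| flask | 0.13 M |  | 10 min |

| run | time / min | E / % | J / % |
|---|---|---|---|
| south-east | 0.417 | 88.8 | 10.0 |
| south-east | 1.00 | 76.3 | 20.3 |
| south-east | 2.00 | 62.1 | 32.9 |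
| south-east | 5.00 | 41.8 | 47.9 |
| north-east | 0.500 | 86.9 | 11.9 |
| north-east | 1.33 | 72.6 | 24.4 |
| north-east | 2.50 | 59.6 | 34.9 |
| north-east | 4.00 | 50.1 | 41.0 |

(scatter of a reading: 0.3 percentage points)
- why nothing more happens at 10 min, or that something still does (all of E has reacted / it is still moving / forward and back rates have come level / Q has run out first)
- how much of the E has reacted by 10 min
- how much J there is at 10 min, in percent of the E charged
- the reaction counts as stopped when no species that holds the E changes by six tenths of a point or more over the second half of the time
- what has gone from E into another species counts as reacted, even if it can come back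

Divide that gap by the exposure, the area under the E curve up to that reading, 3.13 min, and you read from the south-east run 0.0330 min⁻¹, the leak constant, the gap gained per minute per unit of E standing.

Now turn the settings one after the other. For the amount of E, take the north-east run, which has more E: its last reading gives 0.0327 min⁻¹, the same constant within the scatter. For time, hold E at its last south-east reading as a ceiling: the reckoned gap of the asked flask comes to no more than 17.2% by 10 min, and with E somewhat below that reading it gains a little less than 6.9 percentage points over the second half, so I expect the flask to be still moving. For Q, both runs hold the same charge, so reckon by hand: with c(E) and the time held, more Q should draw E down faster, shorten the exposure and shrink the gap.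

The forecast says it is still moving, with 67.8% reacted and 51.4% J, and it reads the gap as “a slow first-order leak of E to an unseen species”.

In the flask, it is still moving, with 66.9% reacted and 51.2% J, so the gap is 15.7%, and 23.5% of what has reacted is not J.

    Q + D ⇌ G (K = 3.30 L mol⁻¹, k = 0.610 L mol⁻¹ min⁻¹)
    E → D (k = 0.0320 min⁻¹)
    D ⇌ L (K = 1.20, k = 0.500 min⁻¹)
    E + Q ⇌ J (K = 12.0 L mol⁻¹, k = 1.40 L mol⁻¹ min⁻¹)

Carry the leak constant to a neighbour flask, charged like this one but with c(Q) at 0.33 M. This flask's gap divided by 0.0330 min⁻¹ gives an exposure of 4.76 min, so its mean E stood above its end value by 21.7% of what had reacted. With 22.1% of E left and 77.9% reacted in the neighbour, the same shape, taken over as an assumption, gives a reckoned gap of 12.9%. The neighbour holds 66.5% of J, a gap of 11.4%.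

(The runs were generated by integration for substances that don't exist; the scatter is artificial.)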